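**Plan**
Locants: unprimed = prenylated chromene (benzene ring A), primed = hydroxylated chromene (benzene ring B).
Retrosynthesis: first the MOM ether and the ring B pyran (O1'–C2', C4'–C4a') go back to a free C8a' phenol; then ring B is cut at C5'–C6' and C6'–C7'; last the ring A pyran and the C8–prenyl bond go back to 4-hydroxybenzaldehyde.
Enabling feature: ring B has oxygen on the adjacent carbons C8a' and C8' and the biaryl carbon C6' para to C8a', so it is a 3-oxy-4-pyranone whose ring oxygen is replaced by C6', the benzylic carbon of a ring A phosphonate.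
Forward order: ring A pyran (propargyl Claisen/oxa-6π), ring B benzene ([5+1] from the pyranone), ring B pyran (second Claisen/oxa-6π), MOM removal.
Stereochemistry: the target has no stereocentre; both chromene alkenes are cis by ring constraint.

Key step: step 8

Assumption: 3-hydroxy-4H-pyran-4-one (pyromeconic acid) is taken as a purchasable compound; it is otherwise reached from kojic acid by oxidation to comenic acid and decarboxylation.

**Route**

Step 1
Reactants: 1 4-hydroxybenzaldehyde; 2 prenyl bromide (1-bromo-3-methylbut-2-ene)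
Product: 3 4-hydroxy-3-(3-methylbut-2-enyl)benzaldehyde
Conditions: KOH (aq.), rt
Reagents that add atoms: none
Why: Ortho C-alkylation of the ambident phenoxide, favoured in water where the oxygen is hydrogen-bonded and directed ortho because the para position carries the formyl group, with the O-prenyl ether as a separable by-product.

Step 2
Reactants: 3 4-hydroxy-3-(3-methylbut-2-enyl)benzaldehyde; 4 3-chloro-3-methylbut-1-yne
Product: 5 4-(2-methylbut-3-yn-2-yloxy)-3-(3-methylbut-2-enyl)benzaldehyde
Conditions: DBU, CuCl2·2H2O (cat.), MeCN, 0 °C → rt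
Reagents that add atoms: none
Why: Copper-catalysed propargylic O-alkylation of the phenoxide by the tertiary propargylic chloride, the standard entry to aryl 1,1-dimethylpropargyl ethers.

Step 3
Reactants: 5 4-(2-methylbut-3-yn-2-yloxy)-3-(3-methylbut-2-enyl)benzaldehyde
Product: 8 2,2-dimethyl-8-(3-methylbut-2-enyl)-2H-chromene-6-carbaldehyde, via allenylphenol 6 (not isolated), via quinone methide 7 (not isolated)
Conditions: PhNEt2, 190 °C
Reagents that add atoms: none
Why: Aromatic propargyl Claisen rearrangement onto the only unsubstituted ortho carbon and enolisation give allenylphenol 6, whose 1,5-hydrogen shift to quinone methide 7 and oxa-6π electrocyclisation close the 2,2-dimethylpyran ring.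

Step 4
Reactants: 8 2,2-dimethyl-8-(3-methylbut-2-enyl)-2H-chromene-6-carbaldehyde
Product: 9 [2,2-dimethyl-8-(3-methylbut-2-enyl)-2H-chromen-6-yl]methanol
Conditions: NaBH4, MeOH, 0 °C
Reagents that add atoms: none
Why: Borohydride reduction of the aldehyde, which leaves the prenyl and chromene alkenes untouched.

Step 5
Reactants: 9 [2,2-dimethyl-8-(3-methylbut-2-enyl)-2H-chromen-6-yl]methanol
Product: 10 6-(bromomethyl)-2,2-dimethyl-8-(3-methylbut-2-enyl)-2H-chromene
Conditions: CBr4, PPh3, CH2Cl2, 0 °C
Reagents that add atoms: carbon tetrabromide, BrC(Br)(Br)Br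
Why: Appel bromination of the benzylic alcohol under neutral conditions, chosen so that no HBr can add to the two alkenes.

Step 6
Reactants: 10 6-(bromomethyl)-2,2-dimethyl-8-(3-methylbut-2-enyl)-2H-chromene
Product: 11 diethyl {[2,2-dimethyl-8-(3-methylbut-2-enyl)-2H-chromen-6-yl]methyl}phosphonate
Conditions: P(OEt)3 (neat), 120 °C
Reagents that add atoms: triethyl phosphite, CCOP(OCC)OCC
Why: Michaelis-Arbuzov reaction of the activated benzylic bromide, driven by loss of volatile bromoethane.

Step 7
Reactants: 12 3-hydroxy-4H-pyran-4-one (pyromeconic acid)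
Product: 13 3-(methoxymethoxy)-4H-pyran-4-one
Conditions: MOMCl, i-Pr2NEt, CH2Cl2, 0 °C → rt
Reagents that add atoms: chloromethyl methyl ether, COCCl
Why: Williamson-type O-alkylation of the acidic enolic hydroxyl gives the acetal that will mask the C8' oxygen.

Step 8
Reactants: 11 diethyl {[2,2-dimethyl-8-(3-methylbut-2-enyl)-2H-chromen-6-yl]methyl}phosphonate; 13 3-(methoxymethoxy)-4H-pyran-4-one
Product: 19 4-[2,2-dimethyl-8-(3-methylbut-2-enyl)-2H-chromen-6-yl]-2-(methoxymethoxy)phenol, via lithiated phosphonate 14 (not isolated), via silyloxypyrylium triflate 15 (not isolated), via 2H-pyran adduct 16 (not isolated), via lithium trienolate 17 (not isolated), via aryl silyl ether 18 (not isolated)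
Conditions: 13, TIPSOTf, CH2Cl2, 0 °C; 11, n-BuLi, THF, −78 °C; combine at −78 °C; LiN(SiMe3)2, −78 °C → rt; AcOH, Bu4NF, rt
Reagents that add atoms: none
Why: Proposed new method: TIPSOTf silylates the carbonyl oxygen of 13 to give pyrylium triflate 15, and lithiated phosphonate 14 adds to an alpha carbon of 15 (C6 is drawn, C2 attack leads to the same arene) to give 2H-pyran 16. LiN(SiMe3)2 then removes the proton next to phosphorus and the ring oxygen is expelled, the anionic counterpart of a retro-oxa-6π opening, which gives trienolate 17, the conjugate base of the ring-opened (Z,Z)-dienal phosphonate. Ring B closes by intramolecular Horner-Wadsworth-Emmons olefination, a 6-exo-trig attack of the phosphorus-stabilised carbanion terminus of 17 on its aldehyde carbon followed by loss of lithium diethyl phosphate, so that C5'-C6' is made in the addition and C6'-C7' in the olefination, and fluoride finally cleaves silyl ether 18 to phenol 19. The closest known reaction types are the conversion of pyrylium salts into benzenes by phosphorus ylides or by nitromethane and base, and the alpha addition of carbon nucleophiles to 4-silyloxypyrylium triflates made from 4-pyranones. No stereocentre is created in the product, the two of 16 being erased on ring opening and aromatisation. The step needs attack at a ring alpha carbon in preference to C4 or silicon, which the 4-silyloxy donor and the bulk of the triisopropylsilyl group should secure, and a cis central alkene in 17 for closure, which is inherited from the pyran ring.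

Step 9
Reactants: 19 4-[2,2-dimethyl-8-(3-methylbut-2-enyl)-2H-chromen-6-yl]-2-(methoxymethoxy)phenol; 4 3-chloro-3-methylbut-1-yne
Product: 20 6-[3-(methoxymethoxy)-4-(2-methylbut-3-yn-2-yloxy)phenyl]-2,2-dimethyl-8-(3-methylbut-2-enyl)-2H-chromene
Conditions: DBU, CuCl2·2H2O (cat.), MeCN, 0 °C → rt
Reagents that add atoms: none
Why: Copper-catalysed propargylic O-alkylation of the single free phenol (the C8a' oxygen), the C8' oxygen being held as its MOM ether.

Step 10
Reactants: 20 6-[3-(methoxymethoxy)-4-(2-methylbut-3-yn-2-yloxy)phenyl]-2,2-dimethyl-8-(3-methylbut-2-enyl)-2H-chromene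
Product: 23 8'-(methoxymethoxy)-2,2,2',2'-tetramethyl-8-(3-methylbut-2-enyl)-2H,2'H-6,6'-bichromene, via allenylphenol 21 (not isolated), via quinone methide 22 (not isolated)
Conditions: o-xylene, 140 °C
Reagents that add atoms: none
Why: The aromatic propargyl Claisen rearrangement can only reach C4a', the one free ortho carbon, and enolisation to 21, 1,5-hydrogen shift to 22 and oxa-6π electrocyclisation then close the ring B pyran.

Step 11
Reactants: 23 8'-(methoxymethoxy)-2,2,2',2'-tetramethyl-8-(3-methylbut-2-enyl)-2H,2'H-6,6'-bichromene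
Product: 24 2,2,2',2'-tetramethyl-8-(3-methylbut-2-enyl)-2H,2'H-6,6'-bichromen-8'-ol (CNP0158232.0)
Conditions: HCl (cat.), MeOH, 40 °C
Reagents that add atoms: none
Why: Acid-catalysed transacetalisation of the aryl MOM ether to methanol, mild enough for the chromene and prenyl alkenes since no phenol lies ortho to the prenyl group for an acid-induced chroman closure.

**Compound list**
1 | 4-hydroxybenzaldehyde | O=Cc1ccc(O)cc1 | starting material
2 | prenyl bromide (1-bromo-3-methylbut-2-ene) | CC(C)=CCBr | starting material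
3 | 4-hydroxy-3-(3-methylbut-2-enyl)benzaldehyde | O=Cc1ccc(O)c(CC=C(C)C)c1 | intermediate
4 | 3-chloro-3-methylbut-1-yne | CC(C)(Cl)C#C | starting material
5 | 4-(2-methylbut-3-yn-2-yloxy)-3-(3-methylbut-2-enyl)benzaldehyde | O=Cc1ccc(OC(C)(C)C#C)c(CC=C(C)C)c1 | intermediate
6 | allenylphenol (formed in the flask): 4-hydroxy-3-(3-methylbuta-1,2-dienyl)-5-(3-methylbut-2-enyl)benzaldehyde | O=Cc1cc(CC=C(C)C)c(O)c(C=C=C(C)C)c1 | intermediate
7 | quinone methide (formed in the flask): (3Z)-3-(3-methylbut-2-enylidene)-5-(3-methylbut-2-enyl)-4-oxocyclohexa-1,5-diene-1-carbaldehyde | O=C1C(CC=C(C)C)=CC(C=O)=C/C1=C/C=C(C)C | intermediate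
8 | 2,2-dimethyl-8-(3-methylbut-2-enyl)-2H-chromene-6-carbaldehyde | O=Cc1cc(CC=C(C)C)c2OC(C)(C)C=Cc2c1 | intermediate
9 | [2,2-dimethyl-8-(3-methylbut-2-enyl)-2H-chromen-6-yl]methanol | OCc1cc(CC=C(C)C)c2OC(C)(C)C=Cc2c1 | intermediate
10 | 6-(bromomethyl)-2,2-dimethyl-8-(3-methylbut-2-enyl)-2H-chromene | BrCc1cc(CC=C(C)C)c2OC(C)(C)C=Cc2c1 | intermediate
11 | diethyl {[2,2-dimethyl-8-(3-methylbut-2-enyl)-2H-chromen-6-yl]methyl}phosphonate | CCOP(=O)(Cc1cc(CC=C(C)C)c2OC(C)(C)C=Cc2c1)OCC | intermediate
12 | 3-hydroxy-4H-pyran-4-one (pyromeconic acid) | O=C1C=COC=C1O | starting material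
13 | 3-(methoxymethoxy)-4H-pyran-4-one | COCOC1=COC=CC1=O | intermediate
14 | lithiated phosphonate (formed in the flask): lithium salt of 11 deprotonated at the benzylic carbon | [Li+].CCOP(=O)([CH-]c1cc(CC=C(C)C)c2OC(C)(C)C=Cc2c1)OCC | intermediate
15 | silyloxypyrylium triflate (formed in the flask): 3-(methoxymethoxy)-4-(triisopropylsilyloxy)pyrylium trifluoromethanesulfonate | COCOc1c[o+]ccc1O[Si](C(C)C)(C(C)C)C(C)C.[O-]S(=O)(=O)C(F)(F)F | intermediate
16 | 2H-pyran adduct (formed in the flask): diethyl {[2,2-dimethyl-8-(3-methylbut-2-enyl)-2H-chromen-6-yl][5-(methoxymethoxy)-4-(triisopropylsilyloxy)-2H-pyran-2-yl]methyl}phosphonate, diastereomer mixture, both stereocentres uncontrolled and lost in the same step | CCOP(=O)(OCC)C(c1cc(CC=C(C)C)c2OC(C)(C)C=Cc2c1)C1OC=C(OCOC)C(O[Si](C(C)C)(C(C)C)C(C)C)=C1 | intermediate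
17 | lithium trienolate (formed in the flask): lithium (1E,3E)-6-(diethoxyphosphoryl)-6-[2,2-dimethyl-8-(3-methylbut-2-enyl)-2H-chromen-6-yl]-2-(methoxymethoxy)-3-(triisopropylsilyloxy)hexa-1,3,5-trien-1-olate, C5=C6 geometry not fixed | [Li+].[O-]/C=C(OCOC)\C(O[Si](C(C)C)(C(C)C)C(C)C)=C/C=C(c1cc(CC=C(C)C)c2OC(C)(C)C=Cc2c1)P(=O)(OCC)OCC | intermediate
18 | aryl silyl ether (formed in the flask): {4-[2,2-dimethyl-8-(3-methylbut-2-enyl)-2H-chromen-6-yl]-2-(methoxymethoxy)phenoxy}triisopropylsilane | COCOc1cc(ccc1O[Si](C(C)C)(C(C)C)C(C)C)-c1cc(CC=C(C)C)c2OC(C)(C)C=Cc2c1 | intermediate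
19 | 4-[2,2-dimethyl-8-(3-methylbut-2-enyl)-2H-chromen-6-yl]-2-(methoxymethoxy)phenol | COCOc1cc(ccc1O)-c1cc(CC=C(C)C)c2OC(C)(C)C=Cc2c1 | intermediate
20 | 6-[3-(methoxymethoxy)-4-(2-methylbut-3-yn-2-yloxy)phenyl]-2,2-dimethyl-8-(3-methylbut-2-enyl)-2H-chromene | COCOc1cc(ccc1OC(C)(C)C#C)-c1cc(CC=C(C)C)c2OC(C)(C)C=Cc2c1 | intermediate
21 | allenylphenol (formed in the flask): 4-[2,2-dimethyl-8-(3-methylbut-2-enyl)-2H-chromen-6-yl]-2-(methoxymethoxy)-6-(3-methylbuta-1,2-dienyl)phenol | COCOc1cc(cc(C=C=C(C)C)c1O)-c1cc(CC=C(C)C)c2OC(C)(C)C=Cc2c1 | intermediate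
22 | quinone methide (formed in the flask): (6Z)-4-[2,2-dimethyl-8-(3-methylbut-2-enyl)-2H-chromen-6-yl]-2-(methoxymethoxy)-6-(3-methylbut-2-enylidene)cyclohexa-2,4-dien-1-one | O=C1C(OCOC)=CC(c2cc(CC=C(C)C)c3OC(C)(C)C=Cc3c2)=C/C1=C/C=C(C)C | intermediate
23 | 8'-(methoxymethoxy)-2,2,2',2'-tetramethyl-8-(3-methylbut-2-enyl)-2H,2'H-6,6'-bichromene | COCOc1cc(cc2C=CC(C)(C)Oc12)-c1cc(CC=C(C)C)c2OC(C)(C)C=Cc2c1 | intermediate
24 | 2,2,2',2'-tetramethyl-8-(3-methylbut-2-enyl)-2H,2'H-6,6'-bichromen-8'-ol (CNP0158232.0) | CC(C)=CCc1cc(-c2cc(O)c3c(c2)C=CC(C)(C)O3)cc2c1OC(C)(C)C=C2 | target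

**Count and risks**
Total steps: 11. Longest linear sequence: 10 (steps 1–6 and 8–11 from 4-hydroxybenzaldehyde; step 7 is a one-step side branch).

Steps most likely to fail:

1. Step 8 (the step labelled as a proposed new method). The silyl group may pass from the pyrylium ion to the carbanion, returning the pyranone. The adduct may also fail to ring-open, or the trienolate may be protonated on work-up instead of closing, so that no arene forms. The fallback uses known chemistry, sets out from 2 and 4 (with purchased 4-bromophenol and catechol) and comes back at 19. 4-Bromophenol is ortho-prenylated with 2 (NaH, toluene) to 4-bromo-2-(3-methylbut-2-enyl)phenol F1 and etherified with 4 (DBU, CuCl2·2H2O cat., MeCN) to 4-bromo-1-(2-methylbut-3-yn-2-yloxy)-2-(3-methylbut-2-enyl)benzene F2. Heating as in step 3 takes F2 through allenylphenol 4-bromo-2-(3-methylbuta-1,2-dienyl)-6-(3-methylbut-2-enyl)phenol F3 and quinone methide (6Z)-4-bromo-6-(3-methylbut-2-enylidene)-2-(3-methylbut-2-enyl)cyclohexa-2,4-dien-1-one F4 to 6-bromo-2,2-dimethyl-8-(3-methylbut-2-enyl)-2H-chromene F5. Miyaura borylation (B2pin2, PdCl2(dppf), KOAc, dioxane, 80 °C) gives 2-[2,2-dimethyl-8-(3-methylbut-2-enyl)-2H-chromen-6-yl]-4,4,5,5-tetramethyl-1,3,2-dioxaborolane F6. Separately, catechol is mono-protected (MOMCl, i-Pr2NEt, CH2Cl2) to 2-(methoxymethoxy)phenol F7 and brominated para to the free hydroxyl (NBS, MeCN, 0 °C) to 4-bromo-2-(methoxymethoxy)phenol F8. Suzuki-Miyaura coupling of F6 with F8 (Pd(PPh3)4, K2CO3, dioxane/H2O, 80 °C) should give 19.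

2. Step 1. O-Alkylation and double alkylation of the ambident phenoxide may outrun mono-C-alkylation and leave little 3. The fallback sets out from 1 and comes back at 3. Compound 1 is etherified with 4 (DBU, CuCl2·2H2O cat., MeCN) to 4-(2-methylbut-3-yn-2-yloxy)benzaldehyde F9. Semi-hydrogenation (H2, Pd/CaCO3 poisoned with Pb(OAc)2, quinoline, EtOAc) gives 4-(2-methylbut-3-en-2-yloxy)benzaldehyde F10. On heating (PhNEt2, 180 °C) the aromatic Claisen rearrangement, with inversion of the allyl unit, should place the linear prenyl group on the ortho carbon and give 3.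

3. Step 9. Etherification of the phenoxide flanked by the MOM ether may be slow while the tertiary chloride is consumed by elimination. The fallback sets out from 19 and comes back at 23, bypassing 20. Compound 19 is condensed with 3-methylbut-2-enal (PhB(OH)2, AcOH, toluene, reflux with azeotropic removal of water). Boron-templated ortho-hydroxyalkylation at C4a', dehydration to quinone methide 22 and oxa-6π closure should give 23. This fallback makes no compound outside the list (F0).

**Further compounds**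
F1 | step 8 | 4-bromo-2-(3-methylbut-2-enyl)phenol | Oc1ccc(Br)cc1CC=C(C)C
F2 | step 8 | 4-bromo-1-(2-methylbut-3-yn-2-yloxy)-2-(3-methylbut-2-enyl)benzene | C#CC(C)(C)Oc1ccc(Br)cc1CC=C(C)C
F3 | step 8 | 4-bromo-2-(3-methylbuta-1,2-dienyl)-6-(3-methylbut-2-enyl)phenol | Oc1c(CC=C(C)C)cc(Br)cc1C=C=C(C)C
F4 | step 8 | (6Z)-4-bromo-6-(3-methylbut-2-enylidene)-2-(3-methylbut-2-enyl)cyclohexa-2,4-dien-1-one | O=C1C(CC=C(C)C)=CC(Br)=C/C1=C/C=C(C)C
F5 | step 8 | 6-bromo-2,2-dimethyl-8-(3-methylbut-2-enyl)-2H-chromene | Brc1cc(CC=C(C)C)c2OC(C)(C)C=Cc2c1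
F6 | step 8 | 2-[2,2-dimethyl-8-(3-methylbut-2-enyl)-2H-chromen-6-yl]-4,4,5,5-tetramethyl-1,3,2-dioxaborolane | CC1(C)OB(OC1(C)C)c1cc(CC=C(C)C)c2OC(C)(C)C=Cc2c1
F7 | step 8 | 2-(methoxymethoxy)phenol | COCOc1ccccc1O
F8 | step 8 | 4-bromo-2-(methoxymethoxy)phenol | COCOc1cc(Br)ccc1O
F9 | step 1 | 4-(2-methylbut-3-yn-2-yloxy)benzaldehyde | O=Cc1ccc(OC(C)(C)C#C)cc1
F10 | step 1 | 4-(2-methylbut-3-en-2-yloxy)benzaldehyde | O=Cc1ccc(OC(C)(C)C=C)cc1
F0 | step 9 | none | none
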